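In the delta run the electrophile stands near 62.5 % from 3.00 h on, with 0.47 equiv of nucleophile charged. So when you repeat a run, watch the nucleophile, the limiting reagent there.

in all of them: electrophile 0.25 M

| flask | nucleophile | free base | protic impurity | remark | time |
|---|---|---|---|---|---|
| delta | 0.47 equiv | 0.80 equiv | 5 mM | run made earlier |  |
| theta | 1.9 equiv | 0.80 equiv | 5 mM | run made earlier |  |
| flask | 0.950 equiv | 0.800 equiv | 5.00 mM |  | 8.0 h |

| run | time / h | electrophile / % | target / % |
|---|---|---|---|
| delta | 1.00 | 76.9 | 23.9 |
| delta | 2.00 | 68.8 | 28.0 |
| delta | 3.00 | 62.3 | 30.6 |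
| delta | 4.00 | 62.5 | 29.3 |
| delta | 5.00 | 61.8 | 31.4 |
| delta | 6.00 | 62.5 | 31.4 |
| theta | 0.333 | 54.6 | 35.9 |
| theta | 1.00 | 31.5 | 41.9 |
| theta | 2.00 | 19.2 | 37.9 |
| theta | 3.00 | 12.3 | 33.9 |
| theta | 4.00 | 9.9 | 27.7 |
| theta | 5.00 | 5.6 | 26.7 |
| theta | 6.00 | 6.5 | 23.7 |

(scatter of a reading: 1 percentage point)

1. part of the electrophile that has reacted at 8.0 h
2. share of the unused nucleophile that is free and not bound as protonated nucleophile, at 8.0 h

- the earlier runs do not show how much of nucleophile is bound; that part of a forecast is a guess

Take the new flask in two extreme versions. I let the protic impurity take its 0.0200 equiv of nucleophile, which leaves 0.930 equiv. If each electrophile stopped at target, it would cost one nucleophile while free base takes its acid. Beyond the 0.800 equiv of free base, the acid would take a second nucleophile as protonated nucleophile. So the nucleophile would stretch to 86.5 % of the electrophile. If each went on to over-reaction product, it would cost two, and 46.5 % would react.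

The real flask lies between. I assume both steps are first order in free nucleophile. Its concentration then cancels from their ratio, the selectivity factor, so the cost follows the depth of conversion and not the charge. The theta run at 1.00 h gives that cost:

electrophile used = 68.5 %

over-reaction product = used − target = 26.6 %

price = (used + over-reaction product) / used = 1.39

This is the price, nucleophile spent per electrophile used. That theta reading has spent 95.1 % of nucleophile per electrophile charged, close to the flask's 0.930 equiv, so the depth fits. The delta run, shallower, paid 1.16. My reckoning for the flask: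

reacted = 0.930 equiv / 1.39 = 66.9 %

The forecast gives 67 % reacted and 50 % free, and says “fr is largely a guess”.

    electrophile + nucleophile → acid set free + target (k = 0.0970 L mol⁻¹ min⁻¹)
    nucleophile + acid set free ⇌ protonated nucleophile, settled at all times (K = 930 L mol⁻¹)
    acid set free + free base ⇌ salt of the base (K = 2.40 × 10⁵ L mol⁻¹, k = 7.96 L mol⁻¹ min⁻¹)
    nucleophile + protic impurity → quenched reagent (k = 26.6 L mol⁻¹ min⁻¹)
    nucleophile + target → over-reaction product (k = 0.0755 L mol⁻¹ min⁻¹)

The flask gives 67.1 % reacted and 96.2 % free, 46 percentage points above the forecast. At 8.00 h the flask holds 0.168 M of salt of the base against 2.32 × 10⁻⁵ M of protonated nucleophile. With 25.6 % over-reaction product, the flask's price is 1.38. In the neighbour at 0.10 M of electrophile, the protic impurity claims 0.0500 equiv, which leaves 0.900 equiv. Divided by the price, that is 64.7 %. That neighbour gives 62.6 %, with 5.3 % of its nucleophile still free.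

All runs were computed on assumed constants; noise was put on by code.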